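**Retrosynthetic overview**
1. Labels: decalin C1–C10 (gem-dimethyl C4, ring-fusion C5–H and C10–CH3, alkene C8=C9). Chain C11–C16 runs outward from C9, and C13a is the hydroxymethyl carbon on C13. Butenolide C17–C20 (C19 carbonyl, C20 OCH2).
2. The plan rests on the trisubstituted alkene C13=C14, where C12 and C15 are cis and C13 carries C13a. This is the pattern left when C12 and C15 add to the same face of the triple bond of an O-silylated propargyl alcohol (C13a–C13≡C14).
3. Disconnections, backwards: the 15Z alkene comes from a C15≡C16 alkyne (semireduction, last step). C16–C17 comes from a Sonogashira coupling with 4-bromofuran-2(5H)-one. C12–C13 and C14–C15 come together from a one-flask, three-component carbocupration/alkynylation.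
4. The C12 bromide is cut from (+)-sclareolide, which already holds C11, C12 and both stereocentres (C5, C10). Acid methanolysis removes the C8 oxygen and sets C8=C9; reduction and bromination follow.
5. Ring order: no ring is formed. Rings A and B of the decalin come intact from sclareolide, and the butenolide ring is brought in as its bromide.

Key step: step 6

Remark: the natural (+)-enantiomer of sclareolide, (3aR,5aS,9aS,9bR), is assumed. Its C5 and C10 map directly onto (4aS,8aS) of the target decalin, and neither centre is touched in the route.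

**Step 1**
Reactants: 1 (+)-sclareolide
Product: 2 methyl 2-[(4aS,8aS)-2,5,5,8a-tetramethyl-3,4,4a,5,6,7,8,8a-octahydronaphthalen-1-yl]acetate
Conditions: conc. H2SO4, MeOH, reflux
Reagents that add atoms: methanol, CO
Why: Acid-promoted E1 opening of the tertiary C8–O bond of the lactone, together with Fischer esterification of the released acid under equilibrating conditions, should place the alkene in the most substituted and thermodynamically preferred C8=C9 position, while C5 and C10 are carried over unchanged from 1.

**Step 2**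
Reactants: 2 methyl ester
Product: 3 2-[(4aS,8aS)-2,5,5,8a-tetramethyl-3,4,4a,5,6,7,8,8a-octahydronaphthalen-1-yl]ethanol
Conditions: LiAlH4, Et2O, 0 °C to rt
Reagents that add atoms: none
Why: Hydride reduction of the ester gives the primary C12 alcohol, and the unactivated tetrasubstituted alkene does not react with LiAlH4.

**Step 3**
Reactants: 3 C12 alcohol
Product: 4 2-[(4aS,8aS)-2,5,5,8a-tetramethyl-3,4,4a,5,6,7,8,8a-octahydronaphthalen-1-yl]ethyl bromide (the C12 bromide)
Conditions: CBr4, PPh3, CH2Cl2, 0 °C
Reagents that add atoms: carbon tetrabromide, BrC(Br)(Br)Br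
Why: In the Appel reaction the oxyphosphonium salt of the primary alcohol is displaced by bromide in an SN2 process under near-neutral conditions that spare the acid-sensitive C8=C9 alkene, and no cyclic ether can form because the C8 oxygen is already gone.

**Step 4**
Reactants: 5 propargyl alcohol
Product: 6 tert-butyldimethyl(prop-2-yn-1-yloxy)silane
Conditions: TBSCl, imidazole, CH2Cl2, 0 °C to rt
Reagents that add atoms: tert-butyldimethylsilyl chloride, CC(C)(C)[Si](C)(C)Cl
Why: Imidazole-promoted silylation of a primary alcohol installs the bulky, weakly basic ether oxygen that the regiochemistry of step 6 requires.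

**Step 5**
Reactants: 7 ethynyltrimethylsilane
Product: 8 (bromoethynyl)trimethylsilane
Conditions: NBS (1.0 equiv), AgNO3 (10 mol %), acetone, rt; used as a solution in pentane
Reagents that add atoms: N-bromosuccinimide, O=C1CCC(=O)N1Br
Why: Silver-catalysed electrophilic bromination of the terminal alkyne runs through the silver acetylide, and one equivalent of NBS keeps the C–Si bond in place.

**Step 6**
Reactants: 4 C12 bromide; 6 tert-butyldimethyl(prop-2-yn-1-yloxy)silane; 8 (bromoethynyl)trimethylsilane
Product: 12 silyl-protected decalin enyne (13E; trimethylsilyl on C16; tert-butyldimethylsilyl on the C13a oxygen), via Grignard reagent 9 (not isolated), via alkylcopper reagent 10 (not isolated), via alkenylcopper adduct 11 (not isolated)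
Conditions: Mg, Et2O, reflux; CuBr·SMe2 (1.0 equiv), Et2O/Me2S, −45 °C; 6 (1.1 equiv), −25 to −15 °C; then TMEDA (2 equiv), 8 (1.3 equiv), THF, −40 to 0 °C; aq NH4Cl/NH3
Reagents that add atoms: magnesium, [Mg] (stays only in 9); CuBr·SMe2, CSC.Br[Cu] (its copper stays only in 10 and 11); only atoms of the three reactants end in 12
Why: Grignard reagent 9 and CuBr·SMe2 give the alkylcopper–MgBr2 reagent 10 (monovalent copper), which binds the triple bond of 6 and adds across it through a four-centre syn transition state, C12 bonding to the substituted carbon C13 and copper ending on the terminal carbon C14. The closest known reaction type is the Normant carbocupration of terminal alkynes, followed by the TMEDA-promoted alkynylation of the alkenylcopper with a 1-bromoalkyne, which proceeds with retention at C14 (oxidative addition to a trivalent copper species, then reductive elimination). No ring closes and no stereocentre is made; the only stereochemical element is the C13=C14 geometry, and syn delivery plus retention puts C12 and C15 cis, that is 13E with C13a trans to C15. The step needs copper on C14, and this is secured by the steric preference of copper for the unsubstituted terminus, by the bulky and weakly basic OTBS oxygen that cannot steer copper to C13 by chelation, and by keeping THF out until the addition is over. It also needs 11 to keep its shape, so the flask stays below about −10 °C until 8 is consumed; in 11 the oxygen sits on C13a, two carbons from the copper-bearing C14, so loss of silyloxide to an allene is not open to this regioisomer. C5 and C10 are remote from the reacting atoms, and the C8=C9 alkene is inert to organocopper reagents.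

**Step 7**
Reactants: 12 silyl-protected decalin enyne
Product: 13 (2E)-2-{2-[(4aS,8aS)-2,5,5,8a-tetramethyl-3,4,4a,5,6,7,8,8a-octahydronaphthalen-1-yl]ethyl}pent-2-en-4-yn-1-ol
Conditions: Bu4NF (2.5 equiv), THF, 0 °C to rt
Reagents that add atoms: none
Why: Fluoride-induced desilylation cleaves the C(sp)–Si and the O–Si bond in one operation, at a stage where the molecule has no base-sensitive group, and leaves the 13E alkene untouched.

**Step 8**
Reactants: 13 enynol; 14 4-bromofuran-2(5H)-one
Product: 15 4-[(3E)-4-(hydroxymethyl)-6-[(4aS,8aS)-2,5,5,8a-tetramethyl-3,4,4a,5,6,7,8,8a-octahydronaphthalen-1-yl]hex-3-en-1-yn-1-yl]furan-2(5H)-one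
Conditions: PdCl2(PPh3)2 (5 mol %), CuI (10 mol %), iPr2NEt, degassed THF, rt
Reagents that add atoms: none
Why: In this Sonogashira coupling the electron-poor vinylogous acyl bromide 14 adds quickly to zerovalent palladium at room temperature, the copper acetylide of 13 transmetalates, the hindered amine does not add to the butenolide, and the free alcohol is tolerated.

**Step 9**
Reactants: 15 dienyne butenolide
Product: 16 target, 4-[(1Z,3E)-4-(hydroxymethyl)-6-[(4aS,8aS)-2,5,5,8a-tetramethyl-3,4,4a,5,6,7,8,8a-octahydronaphthalen-1-yl]hexa-1,3-dien-1-yl]furan-2(5H)-one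
Conditions: Zn(Cu/Ag) couple (freshly made from Zn dust, Cu(OAc)2 and AgNO3, washed), MeOH/H2O with a little THF, rt, argon, dark
Reagents that add atoms: none
Why: In the Boland reduction the Zn(Cu/Ag) couple in aqueous methanol delivers two hydrogens to the same face of a conjugated triple bond on the metal surface, which should give the 15Z alkene and leave the other alkenes, the lactone and the allylic alcohol alone, and as the last step it spares the sensitive Z-triene any further reagent.

**Compound list**
1 | (+)-sclareolide, (3aR,5aS,9aS,9bR) | CC1(CCC[C@]2([C@H]1CC[C@@]3([C@@H]2CC(=O)O3)C)C)C | starting material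
2 | methyl 2-[(4aS,8aS)-2,5,5,8a-tetramethyl-3,4,4a,5,6,7,8,8a-octahydronaphthalen-1-yl]acetate | CC1=C(CC(=O)OC)[C@@]2(C)CCCC(C)(C)[C@@H]2CC1 | intermediate
3 | 2-[(4aS,8aS)-2,5,5,8a-tetramethyl-3,4,4a,5,6,7,8,8a-octahydronaphthalen-1-yl]ethanol | CC1=C(CCO)[C@@]2(C)CCCC(C)(C)[C@@H]2CC1 | intermediate
4 | 2-[(4aS,8aS)-2,5,5,8a-tetramethyl-3,4,4a,5,6,7,8,8a-octahydronaphthalen-1-yl]ethyl bromide | CC1=C(CCBr)[C@@]2(C)CCCC(C)(C)[C@@H]2CC1 | intermediate
5 | propargyl alcohol | C#CCO | starting material
6 | tert-butyldimethyl(prop-2-yn-1-yloxy)silane | C#CCO[Si](C)(C)C(C)(C)C | intermediate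
7 | ethynyltrimethylsilane | C#C[Si](C)(C)C | starting material
8 | (bromoethynyl)trimethylsilane | BrC#C[Si](C)(C)C | intermediate
9 | Grignard reagent of 4 (C12–MgBr) | CC1=C(CC[Mg]Br)[C@@]2(C)CCCC(C)(C)[C@@H]2CC1 | intermediate
10 | alkylcopper reagent (C12–Cu, present as its MgBr2 complex) | CC1=C(CC[Cu])[C@@]2(C)CCCC(C)(C)[C@@H]2CC1 | intermediate
11 | (E)-alkenylcopper adduct (Cu on C14, cis to C12; OTBS on C13a) | CC1=C(CC/C(=C\[Cu])CO[Si](C)(C)C(C)(C)C)[C@@]2(C)CCCC(C)(C)[C@@H]2CC1 | intermediate
12 | tert-butyldimethylsilyl ether of (2E)-2-{2-[(4aS,8aS)-decalinyl]ethyl}-5-(trimethylsilyl)pent-2-en-4-yn-1-ol | CC1=C(CC/C(=C\C#C[Si](C)(C)C)CO[Si](C)(C)C(C)(C)C)[C@@]2(C)CCCC(C)(C)[C@@H]2CC1 | intermediate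
13 | (2E)-2-{2-[(4aS,8aS)-2,5,5,8a-tetramethyl-3,4,4a,5,6,7,8,8a-octahydronaphthalen-1-yl]ethyl}pent-2-en-4-yn-1-ol | CC1=C(CC/C(=C\C#C)CO)[C@@]2(C)CCCC(C)(C)[C@@H]2CC1 | intermediate
14 | 4-bromofuran-2(5H)-one | BrC1=CC(=O)OC1 | starting material
15 | 4-[(3E)-4-(hydroxymethyl)-6-[(4aS,8aS)-decalinyl]hex-3-en-1-yn-1-yl]furan-2(5H)-one | CC1=C(CC/C(=C\C#CC2=CC(=O)OC2)CO)[C@@]2(C)CCCC(C)(C)[C@@H]2CC1 | intermediate
16 | CNP0232848.4, 4-[(1Z,3E)-4-(hydroxymethyl)-6-[(4aS,8aS)-decalinyl]hexa-1,3-dien-1-yl]furan-2(5H)-one | CC1=C(CC/C(=C\C=C/C2=CC(=O)OC2)CO)[C@@]2(C)CCCC(C)(C)[C@@H]2CC1 | target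

**Totals**
Total step count: 9.
Longest linear sequence: 7 steps (1, 2, 3, 6, 7, 8, 9).

**Steps most likely to fail**

**Step 6 (key step).**
- What may go wrong:
  - Copper may be delivered to C13 instead of C14, after which silyloxide is lost.
  - The acetylenic C–H may be metalated instead of the triple bond being added to.
  - The primary alkylcopper may decay thermally before it adds.
  - Bromine–copper exchange may compete with C14–C15 bond formation.
- Fallback, from 4, back at 12. C12–C13 is made by a Negishi coupling on an alkenyl iodide whose geometry is fixed beforehand. Neither the regiochemistry of a carbometalation nor the lifetime of an alkenylcopper then matters.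
  - Ethyl (triphenylphosphoranylidene)acetate is iodinated with N-iodosuccinimide (K2CO3, CH2Cl2, −20 °C) to ethyl iodo(triphenylphosphoranylidene)acetate F1.
  - A Wittig reaction of F1 with commercial 3-(trimethylsilyl)propynal should give ethyl (2Z)-2-iodo-5-(trimethylsilyl)pent-2-en-4-ynoate F2, with the ester trans to the alkynyl group. Any geometric isomer is removed at this small-molecule stage.
  - iBu2AlH (CH2Cl2, −78 °C) gives (2Z)-2-iodo-5-(trimethylsilyl)pent-2-en-4-yn-1-ol F3, and TBSCl/imidazole gives its tert-butyldimethylsilyl ether F4.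
  - Bromide 4 is converted into Grignard reagent 9 as in step 6 and transmetalated with ZnBr2 (THF, 0 °C) to the alkylzinc bromide F5.
  - F5 is coupled with F4 under PdCl2(dppf) catalysis (THF, rt), with retention at C13, to give 12.

**Step 9.**
- What may go wrong:
  - Reduction may run past the alkene stage, or stall on the lipophilic substrate.
  - The new alkene may isomerise from Z to E.
  - The Z-triene may undergo a thermal hydrogen shift or electrocyclisation during a long reaction.
- Fallback, from 13, back at 16. The Z alkene is set before the butenolide is attached, and C16–C17 is then closed by a stereoretentive coupling.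
  - 13 is iodinated at the alkyne terminus (N-iodosuccinimide, AgNO3 cat., acetone, 0 °C, dark) to (2E)-2-{2-[(4aS,8aS)-decalinyl]ethyl}-5-iodopent-2-en-4-yn-1-ol F6.
  - Diimide reduction of F6 (2-nitrobenzenesulfonyl hydrazide, Et3N, THF/iPrOH, rt) gives (2E,4Z)-2-{2-[(4aS,8aS)-decalinyl]ethyl}-5-iodopenta-2,4-dien-1-ol F7.
  - Bromide 14 is stannylated (Bu3SnSnBu3, Pd(PPh3)4, toluene, 90 °C) to 4-(tributylstannyl)furan-2(5H)-one F8.
  - Stille coupling of F7 with F8 (Pd2(dba)3, AsPh3, CuI, NMP, rt) gives 16 directly.

**Step 1.**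
- What may go wrong:
  - Positional selection of the alkene may be incomplete, with the C7=C8 or exocyclic isomers persisting.
  - The acid may close back to a lactone.
  - Cationic hydride or methyl shifts may start from C8.
- Fallback, from 1, back at 3. The alkene position is enforced by conjugation instead of by equilibration, at the price of removing and re-adding C12.
  - The enolate of 1 (KN(SiMe3)2, THF, −78 °C) is oxidised with a Davis oxaziridine to 11-hydroxysclareolide F9. Either C11 epimer serves, because this centre is lost later.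
  - LiAlH4 (THF, reflux) gives the 8,11,12-triol F10.
  - NaIO4 (THF/H2O) cleaves the C11–C12 glycol to 8α-hydroxydriman-11-al F11.
  - Acid-catalysed dehydration (p-TsOH, toluene, 80 °C) gives the conjugated drim-8-en-11-al F12.
  - Wittig methylenation (Ph3P=CH2, THF) gives the 1-vinyl diene F13.
  - 9-BBN adds to the terminal carbon only, giving the B-alkyl-9-borabicyclononane F14.
  - Oxidation of F14 with NaOH/H2O2 gives 3.

**Further compounds**
F1 | step 6 | ethyl iodo(triphenylphosphoranylidene)acetate | CCOC(=O)C(I)=P(c1ccccc1)(c1ccccc1)c1ccccc1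
F2 | step 6 | ethyl (2Z)-2-iodo-5-(trimethylsilyl)pent-2-en-4-ynoate | I/C(=C\C#C[Si](C)(C)C)C(=O)OCC
F3 | step 6 | (2Z)-2-iodo-5-(trimethylsilyl)pent-2-en-4-yn-1-ol | I/C(=C\C#C[Si](C)(C)C)CO
F4 | step 6 | tert-butyldimethylsilyl ether of F3 | I/C(=C\C#C[Si](C)(C)C)CO[Si](C)(C)C(C)(C)C
F5 | step 6 | alkylzinc bromide of 4 (C12–ZnBr) | CC1=C(CC[Zn]Br)[C@@]2(C)CCCC(C)(C)[C@@H]2CC1
F6 | step 9 | (2E)-2-{2-[(4aS,8aS)-decalinyl]ethyl}-5-iodopent-2-en-4-yn-1-ol | CC1=C(CC/C(=C\C#CI)CO)[C@@]2(C)CCCC(C)(C)[C@@H]2CC1
F7 | step 9 | (2E,4Z)-2-{2-[(4aS,8aS)-decalinyl]ethyl}-5-iodopenta-2,4-dien-1-ol | CC1=C(CC/C(=C\C=C/I)CO)[C@@]2(C)CCCC(C)(C)[C@@H]2CC1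
F8 | step 9 | 4-(tributylstannyl)furan-2(5H)-one | CCCC[Sn](CCCC)(CCCC)C1=CC(=O)OC1
F9 | step 1 | 11-hydroxysclareolide (C11 configuration open) | CC1(CCC[C@]2([C@H]1CC[C@@]3([C@@H]2C(O)C(=O)O3)C)C)C
F10 | step 1 | 8,11,12-triol from reduction of F9 (C11 configuration open) | CC1(CCC[C@]2([C@H]1CC[C@@](O)([C@@H]2C(O)CO)C)C)C
F11 | step 1 | 8α-hydroxydriman-11-al | CC1(CCC[C@]2([C@H]1CC[C@@](O)([C@@H]2C=O)C)C)C
F12 | step 1 | drim-8-en-11-al, (4aS,8aS)-2,5,5,8a-tetramethyl-3,4,4a,5,6,7,8,8a-octahydronaphthalene-1-carbaldehyde | CC1=C(C=O)[C@@]2(C)CCCC(C)(C)[C@@H]2CC1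
F13 | step 1 | (4aS,8aS)-1-ethenyl-2,5,5,8a-tetramethyl-3,4,4a,5,6,7,8,8a-octahydronaphthalene | CC1=C(C=C)[C@@]2(C)CCCC(C)(C)[C@@H]2CC1
F14 | step 1 | 9-{2-[(4aS,8aS)-decalinyl]ethyl}-9-borabicyclo[3.3.1]nonane | CC1=C(CCB3C4CCCC3CCC4)[C@@]2(C)CCCC(C)(C)[C@@H]2CC1
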